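**Retrosynthetic overview**

- Ring B is closed last: O2–C3 by 6-endo addition of the C1 hydroxyl to a C4a-alkynyl 5-chloro-enone; C4a–C4 comes from Sonogashira coupling of a C4a enol triflate (ring A 1,3-dione, chlorinated at C5) with the C4/C3/C9–C11 enyne side chain.
- The plan rests on ring A (C4a–C5–C6–C7–C8–C8a): oxygen on C4a and C6 flanking C5, next to the contiguous stereotriad C7 (OH, CH3), C8 (OH), C8a (CH2O). A 2-C- and 4-C-branched hex-5-enopyranoside delivers exactly this on Ferrier carbocyclisation (sugar C1–C6 = C4a, C8a, C8, C7, C6, C5), which forms C4a–C5.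
- The pyranoside comes from 4,6-O-benzylidene-D-glucal: hydroxyl-directed cyclopropanation and iodonium/methanol ring opening put the C1H2–O branch on sugar C2 cis to O3; a 4-ulose and MeMgBr give the axial tertiary alcohol (C7); a 6-iodide is eliminated to the enol ether.
- The side chain comes from (S)-5-(hydroxymethyl)furan-2(5H)-one: trans cuprate addition (C3′), lactone-to-ether reduction, chelation-controlled MeMgBr addition to a diynone (C11), hydride trans-reduction to the (E)-enyne.
- Order of ring formation: ring A (step 12), tetrahydrofuran ring (taken from the butenolide, step 18), ring B (step 26).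

Key step: step 12

Assumption: the target is numbered as a 1H-isochromene (C1H2, O2, C3, C4, C4a, C5–C8, C8a; side chain C9–C11; tetrahydrofuran C2′–C5′), sugar intermediates keep carbohydrate numbering with the oxygen of the 2-C-hydroxymethyl branch called O2a, compound 1 is taken as a catalogue compound, and 15 is carried on as the mixture of C4a carbinol epimers.

**Route**

Step 1
Reactants: 1 4,6-O-benzylidene-D-glucal
Product: 2 β-face 1,2-cyclopropane of 1 (1,5-anhydro-4,6-O-benzylidene-2-deoxy-1,2-C-methylene hexitol, CH2 bridge syn to the free 3-OH)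
Conditions: Et2Zn, CH2I2, CH2Cl2, 0 °C → rt
Reagents that add atoms: diiodomethane, ICI
Why: Simmons–Smith cyclopropanation (Furukawa variant) of the electron-rich enol ether, in which the zinc alkoxide of the allylic 3-OH delivers the carbenoid to the β-face, so the new C1–CH2 and C2–CH2 bonds are syn to O3.

Step 2
Reactants: 2 β-face 1,2-cyclopropane
Product: 3 methyl 4,6-O-benzylidene-2-deoxy-2-C-(iodomethyl)-α-D-mannopyranoside
Conditions: NIS, MeOH/CH2Cl2, 0 °C → rt
Reagents that add atoms: N-iodosuccinimide, O=C1CCC(=O)N1I; methanol, CO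
Why: Electrophilic ring opening of the donor-substituted cyclopropane: iodonium attacks the CH2 and cleaves the C1–CH2 bond with ring-oxygen assistance, the C2–CH2 bond (β-face, manno-type C2) is untouched, and methanol should add to the oxocarbenium ion axially, trans to the C2 branch (either anomer would serve, since C1 becomes sp2 later).

Step 3
Reactants: 3 methyl 4,6-O-benzylidene-2-deoxy-2-C-(iodomethyl)-α-D-mannopyranoside
Product: 5 methyl 4,6-O-benzylidene-2-deoxy-2-C-(hydroxymethyl)-α-D-mannopyranoside, via 2-C-acetoxymethyl glycoside 4 (not isolated)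
Conditions: CsOAc, 18-crown-6, DMF, 70 °C; then K2CO3, MeOH, rt
Reagents that add atoms: caesium acetate, CC(=O)[O-].[Cs+]
Why: SN2 displacement of the primary iodide by acetate followed by base-catalysed methanolysis of the ester (Zemplén type), neither of which touches a stereocentre.

Step 4
Reactants: 5 methyl 4,6-O-benzylidene-2-deoxy-2-C-(hydroxymethyl)-α-D-mannopyranoside
Product: 6 3-O,2a-O-(di-tert-butylsilanediyl) derivative of 5 (six-membered dioxasilinane cis-fused across C2–C3)
Conditions: tBu2Si(OTf)2, 2,6-lutidine, CH2Cl2, 0 °C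
Reagents that add atoms: di-tert-butylsilyl bis(trifluoromethanesulfonate), CC(C)(C)[Si](OS(=O)(=O)C(F)(F)F)(OS(=O)(=O)C(F)(F)F)C(C)(C)C
Why: Silylene formation on a cis-1,3-diol (equatorial O3 and the axial CH2OH branch on the same face) protects both oxygens in one step with a group that should survive the acid, organometallic, basic and oxidative steps that follow.

Step 5
Reactants: 6 silylene benzylidene acetal
Product: 7 methyl 6-O-benzyl-2-deoxy-2-C-(hydroxymethyl)-α-D-mannopyranoside 3-O,2a-O-(di-tert-butylsilanediyl) ether (free 4-OH)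
Conditions: Et3SiH, TfOH, 4 Å MS, CH2Cl2, −78 °C
Reagents that add atoms: none
Why: Regioselective reductive opening of the 4,6-O-benzylidene acetal by acid-activated silane reduction, which with Et3SiH/TfOH leaves the benzyl group on the primary O6 and frees the 4-OH.

Step 6
Reactants: 7 4-alcohol
Product: 8 methyl 6-O-benzyl-2-deoxy-2-C-(hydroxymethyl)-α-D-lyxo-hexopyranosid-4-ulose 3-O,2a-O-(di-tert-butylsilanediyl) ether
Conditions: Dess–Martin periodinane, NaHCO3, CH2Cl2, rt
Reagents that add atoms: none
Why: Dess–Martin oxidation of the secondary alcohol under buffered, non-basic conditions, which should avoid epimerisation at C3/C5 and β-elimination of the 4-ulose.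

Step 7
Reactants: 8 4-ulose
Product: 9 methyl 6-O-benzyl-2-deoxy-2-C-(hydroxymethyl)-4-C-methyl-α-D-talopyranoside 3-O,2a-O-(di-tert-butylsilanediyl) ether (tertiary 4-OH axial on the β-face, 4-CH3 equatorial)
Conditions: MeMgBr, THF, −78 °C; aq. NH4Cl
Reagents that add atoms: methylmagnesium bromide, C[Mg]Br
Why: Grignard 1,2-addition in which the axial CH2O branch at C2, 1,3-diaxial to the top face of C4, blocks axial attack, so methyl should enter equatorially from the α-face and the new tertiary hydroxyl is axial on the β-face, cis to O3, which is the C7 configuration of the target.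

Step 8
Reactants: 9 tertiary alcohol
Product: 10 4-O-triethylsilyl ether of 9
Conditions: Et3SiOTf, 2,6-lutidine, CH2Cl2, 0 °C → rt
Reagents that add atoms: triethylsilyl trifluoromethanesulfonate, CC[Si](CC)(CC)OS(=O)(=O)C(F)(F)F
Why: Silylation of the hindered tertiary alcohol with the reactive silyl triflate, so that this hydroxyl cannot trap the aldehyde of the key step as a lactol or interfere with the later triflation.

Step 9
Reactants: 10 4-O-triethylsilyl 6-O-benzyl ether
Product: 11 methyl 2-deoxy-2-C-(hydroxymethyl)-4-C-methyl-4-O-triethylsilyl-α-D-talopyranoside 3-O,2a-O-(di-tert-butylsilanediyl) ether (free 6-OH)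
Conditions: H2 (1 atm), Pd/C, EtOAc, rt
Reagents that add atoms: none
Why: Hydrogenolysis of the only benzyl ether; the silyl ether, the silylene and the methyl glycoside are inert to H2 over Pd/C in ethyl acetate.

Step 10
Reactants: 11 6-alcohol
Product: 12 6-deoxy-6-iodo derivative of 11
Conditions: I2, PPh3, imidazole, toluene, 60 °C
Reagents that add atoms: iodine, II
Why: Appel-type (Garegg–Samuelsson) iodination via the alkoxyphosphonium salt, possible only at the primary alcohol.

Step 11
Reactants: 12 6-iodide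
Product: 13 methyl 2,6-dideoxy-2-C-(hydroxymethyl)-4-C-methyl-4-O-triethylsilyl-hex-5-enopyranoside 3-O,2a-O-(di-tert-butylsilanediyl) ether (β-L-ribo by the rules, drawn as the α-D-talo-derived ring: 1-OMe on the α-face; C2 branch, O3 and O4 on the β-face; exocyclic C5=C6)
Conditions: DBU, THF, reflux
Reagents that add atoms: none
Why: E2 dehydroiodination in which H5 is the only β-hydrogen, giving the exocyclic enol ether.

Step 12
Reactants: 13 hex-5-enopyranoside
Product: 15 ring A β-hydroxy ketone (C6=O, C5H2, C4a–OH as both epimers, C7(CH3)(OSiEt3), C8–O and C8a–CH2O joined by the silylene), via mercurio keto aldehyde 14 (not isolated)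
Conditions: Hg(OCOCF3)2 (10 mol%), acetone/H2O (2:1), rt
Reagents that add atoms: water, O
Why: Ferrier carbocyclisation: Markovnikov hydroxymercuration of the exocyclic enol ether (OH to sugar C5, Hg to C6) gives a hemiketal that collapses to the 5-ketone and releases the anomeric carbon as an aldehyde with loss of methanol (14). The α-mercurio ketone then acts as a regiodefined enolate and adds to that aldehyde, forming C4a–C5 and closing ring A in a 6-(enolendo)-exo-trig aldol, with the divalent mercury salt set free again so that it turns over. The closest known reaction is the carbocyclisation of 6-deoxyhex-5-enopyranosides with catalytic Hg(OCOCF3)2 in aqueous acetone. The only new stereocentre is the C4a carbinol, which is not controlled (a chair-like aldol transition state usually places the hydroxyl trans to the sugar C3 oxygen) and need not be, because step 13 oxidises it. The step needs unambiguous enolisation, secured because the other α-carbon (C7) is quaternary, and it needs the C8a configuration and the β-hydroxy ketone to survive without epimerisation or dehydration, which the near-neutral medium and the fast intramolecular aldol should allow; C7, C8 and C8a are carried over unchanged.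

Step 13
Reactants: 15 ring A β-hydroxy ketone
Product: 16 ring A 1,3-dione (C4a=O, C6=O)
Conditions: Dess–Martin periodinane, NaHCO3, CH2Cl2, 0 °C → rt
Reagents that add atoms: none
Why: Dess–Martin oxidation of a β-hydroxy ketone to the 1,3-dione under non-basic conditions that avoid dehydration; it removes the uncontrolled C4a stereocentre.

Step 14
Reactants: 16 ring A 1,3-dione
Product: 17 5-chloro ring A 1,3-dione (drawn as the C4a enol)
Conditions: NCS (1.0 equiv), CH2Cl2, 0 °C
Reagents that add atoms: N-chlorosuccinimide, O=C1CCC(=O)N1Cl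
Why: Electrophilic chlorination of the dione enol at the doubly activated C5.

Step 15
Reactants: 17 5-chloro 1,3-dione
Product: 18 C4a enol triflate (5-chloro-6-oxo-4a-trifluoromethanesulfonyloxy enone of ring A)
Conditions: Tf2O, iPr2NEt, CH2Cl2, −78 °C
Reagents that add atoms: trifluoromethanesulfonic anhydride, O=S(=O)(OS(=O)(=O)C(F)(F)F)C(F)(F)F
Why: O-sulfonylation of the dione enolate at the less hindered oxygen: the oxygen on C4a is flanked by the tertiary C8a–H, whereas the oxygen on C6 is shielded by the quaternary C7 with its methyl and triethylsilyloxy groups, so the C4a triflate should predominate.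

Step 16
Reactants: 19 (S)-5-(hydroxymethyl)furan-2(5H)-one
Product: 20 (S)-5-[(tert-butyldiphenylsilyloxy)methyl]furan-2(5H)-one
Conditions: TBDPSCl, imidazole, CH2Cl2, rt
Reagents that add atoms: tert-butyl(chloro)diphenylsilane, CC(C)(C)[Si](Cl)(c1ccccc1)c1ccccc1
Why: Silylation of the primary alcohol, giving the bulky C5 substituent that directs the next step.

Step 17
Reactants: 20 silylated butenolide
Product: 21 (4S,5S)-5-[(tert-butyldiphenylsilyloxy)methyl]-4-methyldihydrofuran-2(3H)-one
Conditions: Me2CuLi (MeLi, CuI), Et2O, −78 → −40 °C; aq. NH4Cl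
Reagents that add atoms: lithium dimethylcuprate (from methyllithium, [Li]C, and CuI), [Li+].C[Cu-]C
Why: Conjugate addition of the Gilman cuprate to the butenolide anti to the bulky C5 substituent gives the 4,5-trans lactone, which sets C3′ relative to C2′.

Step 18
Reactants: 21 trans lactone
Product: 23 tert-butyl{[(2S,3S)-3-methyltetrahydrofuran-2-yl]methoxy}diphenylsilane, via lactol 22 (not isolated)
Conditions: iBu2AlH, CH2Cl2, −78 °C; then Et3SiH, BF3·OEt2, CH2Cl2, −78 → −20 °C
Reagents that add atoms: none
Why: Partial reduction of the lactone to the lactol and ionic deoxygenation of the derived oxocarbenium ion with silane converts the lactone carbonyl into the ring CH2 without touching either stereocentre.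

Step 19
Reactants: 23 silyl ether
Product: 24 [(2S,3S)-3-methyltetrahydrofuran-2-yl]methanol
Conditions: Bu4NF, THF, rt
Reagents that add atoms: none
Why: Fluoride cleavage of the silyl ether.

Step 20
Reactants: 24 primary alcohol
Product: 25 (2S,3S)-3-methyltetrahydrofuran-2-carboxylic acid
Conditions: TEMPO (cat.), PhI(OAc)2, MeCN/H2O, rt
Reagents that add atoms: water, O
Why: Oxoammonium oxidation takes the primary alcohol through the aldehyde hydrate to the acid; the 2,3-trans arrangement is the thermodynamically favoured one, so the α-centre is not at risk.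

Step 21
Reactants: 25 carboxylic acid
Product: 26 (2S,3S)-N-methoxy-N,3-dimethyltetrahydrofuran-2-carboxamide
Conditions: MeNH(OMe)·HCl, EDCI, N-methylmorpholine, CH2Cl2, 0 °C → rt
Reagents that add atoms: N,O-dimethylhydroxylamine hydrochloride, CNOC.Cl
Why: Carbodiimide amide coupling to the Weinreb amide.

Step 22
Reactants: 26 Weinreb amide; 27 1,4-bis(trimethylsilyl)buta-1,3-diyne
Product: 29 1-[(2S,3S)-3-methyltetrahydrofuran-2-yl]-5-(trimethylsilyl)penta-2,4-diyn-1-one, via lithium diynide 28 (not isolated)
Conditions: 27, MeLi·LiBr, THF, 0 °C → rt; then 26, −78 °C; aq. NH4Cl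
Reagents that add atoms: none
Why: Mono-desilylative lithiation of the bis-silyl diyne gives the lithium diynide, which acylates once at the Weinreb amide because the chelated tetrahedral intermediate survives until work-up.

Step 23
Reactants: 29 diynone
Product: 30 (2R)-2-[(2S,3S)-3-methyltetrahydrofuran-2-yl]-6-(trimethylsilyl)hexa-3,5-diyn-2-ol
Conditions: MeMgBr, THF, −78 °C; aq. NH4Cl
Reagents that add atoms: methylmagnesium bromide, C[Mg]Br
Why: Chelation-controlled (Cram-chelate) Grignard addition: magnesium bridges the ketone and ring oxygens, the ring body shields one face, and methyl should add from the side of the C2′ hydrogen to give the (R)-tertiary alcohol, C11 of the target.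

Step 24
Reactants: 30 diynol
Product: 32 (2R,3E)-2-[(2S,3S)-3-methyltetrahydrofuran-2-yl]hex-3-en-5-yn-2-ol, via silylated enynol 31 (not isolated)
Conditions: NaAlH2(OCH2CH2OMe)2, THF, 0 °C; aqueous work-up; then K2CO3, MeOH, rt
Reagents that add atoms: none
Why: Alkoxide-directed trans-hydroalumination reduces only the propargylic triple bond (the distal silylalkyne has no directing group) to the (E)-alkene after protonation, and carbonate in methanol then removes the alkynyl silyl group.

Step 25
Reactants: 18 C4a enol triflate; 32 side-chain enyne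
Product: 33 C4a-alkynyl 5-chloro-enone (ring A bearing at C4a the (3E,5R)-5-hydroxy-5-[(2S,3S)-3-methyltetrahydrofuran-2-yl]hex-3-en-1-ynyl group; O1/O8 silylene and C7–OSiEt3 retained)
Conditions: PdCl2(PPh3)2 (5 mol%), CuI (10 mol%), Et3N, THF, rt, degassed
Reagents that add atoms: none
Why: Sonogashira coupling, in which zerovalent palladium inserts into the activated vinylogous acyl C–OTf bond much faster than into the α-C–Cl bond and the free tertiary alcohol is tolerated.

Step 26
Reactants: 33 C4a-alkynyl 5-chloro-enone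
Product: 35 (7R,8R,8aS)-5-chloro-7,8-dihydroxy-3-[(1E,3R)-3-hydroxy-3-[(2S,3S)-3-methyltetrahydrofuran-2-yl]but-1-en-1-yl]-7-methyl-1,7,8,8a-tetrahydro-6H-isochromen-6-one, via triol enynone 34 (not isolated)
Conditions: HF·pyridine, pyridine, THF, 0 °C → rt; then DBU (0.1 equiv), CH2Cl2, 0 °C
Reagents that add atoms: none
Why: Fluoride removes the silylene and the triethylsilyl ether, and the liberated C1 hydroxyl then adds to C3, the δ-position of the alkynyl chloro-enone, in a base-catalysed 6-endo-dig oxa-Michael (1,6-) addition that is favoured over 5-exo attack at the non-electrophilic C4 (closure through O8 would need a bridged ring with a bridgehead alkene), protonation at C4 giving the conjugated dienone of ring B.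

**Compound list**

1 | 4,6-O-benzylidene-D-glucal | C1=C[C@@H](O)[C@@H]2O[C@H](c3ccccc3)OC[C@H]2O1 | starting material
2 | β-face 1,2-cyclopropane of 1 (CH2 syn to 3-OH) | C1[C@@H]2O[C@@H]3CO[C@@H](c4ccccc4)O[C@H]3[C@H](O)[C@H]12 | intermediate
3 | methyl 4,6-O-benzylidene-2-deoxy-2-C-(iodomethyl)-α-D-mannopyranoside | CO[C@H]1O[C@@H]2CO[C@@H](c3ccccc3)O[C@H]2[C@H](O)[C@@H]1CI | intermediate
4 | methyl 2-C-(acetoxymethyl)-4,6-O-benzylidene-2-deoxy-α-D-mannopyranoside (not isolated) | CO[C@H]1O[C@@H]2CO[C@@H](c3ccccc3)O[C@H]2[C@H](O)[C@@H]1COC(C)=O | intermediate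
5 | methyl 4,6-O-benzylidene-2-deoxy-2-C-(hydroxymethyl)-α-D-mannopyranoside | CO[C@H]1O[C@@H]2CO[C@@H](c3ccccc3)O[C@H]2[C@H](O)[C@@H]1CO | intermediate
6 | 3-O,2a-O-(di-tert-butylsilanediyl) derivative of 5 | CO[C@H]1O[C@@H]2CO[C@@H](c3ccccc3)O[C@H]2[C@@H]4O[Si](C(C)(C)C)(C(C)(C)C)OC[C@H]14 | intermediate
7 | methyl 6-O-benzyl-2-deoxy-2-C-(hydroxymethyl)-α-D-mannopyranoside 3-O,2a-O-silylene, 4-OH free | CO[C@H]1O[C@H](COCc2ccccc2)[C@@H](O)[C@@H]4O[Si](C(C)(C)C)(C(C)(C)C)OC[C@H]14 | intermediate
8 | corresponding α-D-lyxo-hexopyranosid-4-ulose | CO[C@H]1O[C@H](COCc2ccccc2)C(=O)[C@@H]4O[Si](C(C)(C)C)(C(C)(C)C)OC[C@H]14 | intermediate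
9 | methyl 6-O-benzyl-2-deoxy-2-C-(hydroxymethyl)-4-C-methyl-α-D-talopyranoside 3-O,2a-O-silylene | CO[C@H]1O[C@H](COCc2ccccc2)[C@](C)(O)[C@@H]4O[Si](C(C)(C)C)(C(C)(C)C)OC[C@H]14 | intermediate
10 | 4-O-triethylsilyl ether of 9 | CO[C@H]1O[C@H](COCc2ccccc2)[C@](C)(O[Si](CC)(CC)CC)[C@@H]4O[Si](C(C)(C)C)(C(C)(C)C)OC[C@H]14 | intermediate
11 | 6-alcohol (debenzylated 10) | CO[C@H]1O[C@H](CO)[C@](C)(O[Si](CC)(CC)CC)[C@@H]4O[Si](C(C)(C)C)(C(C)(C)C)OC[C@H]14 | intermediate
12 | 6-deoxy-6-iodo derivative of 11 | CO[C@H]1O[C@H](CI)[C@](C)(O[Si](CC)(CC)CC)[C@@H]4O[Si](C(C)(C)C)(C(C)(C)C)OC[C@H]14 | intermediate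
13 | methyl 2,6-dideoxy-2-C-(hydroxymethyl)-4-C-methyl-4-O-triethylsilyl-hex-5-enopyranoside 3-O,2a-O-silylene (key-step precursor) | CO[C@H]1OC(=C)[C@](C)(O[Si](CC)(CC)CC)[C@@H]4O[Si](C(C)(C)C)(C(C)(C)C)OC[C@H]14 | intermediate
14 | open-chain C6-mercurio 5-keto aldehyde (not isolated) | O=C[C@H]1CO[Si](C(C)(C)C)(C(C)(C)C)O[C@H]1[C@@](C)(O[Si](CC)(CC)CC)C(=O)C[Hg]OC(=O)C(F)(F)F | intermediate
15 | ring A β-hydroxy ketone, C4a epimers (key-step product) | O=C1CC(O)[C@H]2CO[Si](C(C)(C)C)(C(C)(C)C)O[C@H]2[C@@]1(C)O[Si](CC)(CC)CC | intermediate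
16 | ring A 1,3-dione | O=C1CC(=O)[C@H]2CO[Si](C(C)(C)C)(C(C)(C)C)O[C@H]2[C@@]1(C)O[Si](CC)(CC)CC | intermediate
17 | 5-chloro ring A 1,3-dione (C4a enol form) | O=C1C(Cl)=C(O)[C@H]2CO[Si](C(C)(C)C)(C(C)(C)C)O[C@H]2[C@@]1(C)O[Si](CC)(CC)CC | intermediate
18 | C4a enol triflate | O=C1C(Cl)=C(OS(=O)(=O)C(F)(F)F)[C@H]2CO[Si](C(C)(C)C)(C(C)(C)C)O[C@H]2[C@@]1(C)O[Si](CC)(CC)CC | intermediate
19 | (S)-5-(hydroxymethyl)furan-2(5H)-one | O=C1C=C[C@@H](CO)O1 | starting material
20 | (S)-5-[(tert-butyldiphenylsilyloxy)methyl]furan-2(5H)-one | O=C1C=C[C@@H](CO[Si](c2ccccc2)(c2ccccc2)C(C)(C)C)O1 | intermediate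
21 | (4S,5S)-5-[(tert-butyldiphenylsilyloxy)methyl]-4-methyldihydrofuran-2(3H)-one | O=C1C[C@H](C)[C@@H](CO[Si](c2ccccc2)(c2ccccc2)C(C)(C)C)O1 | intermediate
22 | (4S,5S)-5-[(tert-butyldiphenylsilyloxy)methyl]-4-methyltetrahydrofuran-2-ol, lactol anomers (not isolated) | OC1C[C@H](C)[C@@H](CO[Si](c2ccccc2)(c2ccccc2)C(C)(C)C)O1 | intermediate
23 | tert-butyl{[(2S,3S)-3-methyltetrahydrofuran-2-yl]methoxy}diphenylsilane | C[C@H]1CCO[C@@H]1CO[Si](c1ccccc1)(c1ccccc1)C(C)(C)C | intermediate
24 | [(2S,3S)-3-methyltetrahydrofuran-2-yl]methanol | C[C@H]1CCO[C@@H]1CO | intermediate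
25 | (2S,3S)-3-methyltetrahydrofuran-2-carboxylic acid | C[C@H]1CCO[C@@H]1C(=O)O | intermediate
26 | (2S,3S)-N-methoxy-N,3-dimethyltetrahydrofuran-2-carboxamide | C[C@H]1CCO[C@@H]1C(=O)N(C)OC | intermediate
27 | 1,4-bis(trimethylsilyl)buta-1,3-diyne | C[Si](C)(C)C#CC#C[Si](C)(C)C | starting material
28 | lithium (trimethylsilyl)buta-1,3-diynide (not isolated) | [Li]C#CC#C[Si](C)(C)C | intermediate
29 | 1-[(2S,3S)-3-methyltetrahydrofuran-2-yl]-5-(trimethylsilyl)penta-2,4-diyn-1-one | C[C@H]1CCO[C@@H]1C(=O)C#CC#C[Si](C)(C)C | intermediate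
30 | (2R)-2-[(2S,3S)-3-methyltetrahydrofuran-2-yl]-6-(trimethylsilyl)hexa-3,5-diyn-2-ol | C[C@H]1CCO[C@@H]1[C@](C)(O)C#CC#C[Si](C)(C)C | intermediate
31 | (2R,3E)-2-[(2S,3S)-3-methyltetrahydrofuran-2-yl]-6-(trimethylsilyl)hex-3-en-5-yn-2-ol (not isolated) | C[C@H]1CCO[C@@H]1[C@](C)(O)/C=C/C#C[Si](C)(C)C | intermediate
32 | (2R,3E)-2-[(2S,3S)-3-methyltetrahydrofuran-2-yl]hex-3-en-5-yn-2-ol | C[C@H]1CCO[C@@H]1[C@](C)(O)/C=C/C#C | intermediate
33 | C4a-alkynyl 5-chloro-enone, O1/O8 silylene, C7–OSiEt3 | O=C1C(Cl)=C(C#C/C=C/[C@@](C)(O)[C@H]3OCC[C@@H]3C)[C@H]2CO[Si](C(C)(C)C)(C(C)(C)C)O[C@H]2[C@@]1(C)O[Si](CC)(CC)CC | intermediate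
34 | desilylated triol enynone (not isolated) | O=C1C(Cl)=C(C#C/C=C/[C@@](C)(O)[C@H]3OCC[C@@H]3C)[C@@H](CO)[C@@H](O)[C@@]1(C)O | intermediate
35 | (7R,8R,8aS)-5-chloro-7,8-dihydroxy-3-[(1E,3R)-3-hydroxy-3-[(2S,3S)-3-methyltetrahydrofuran-2-yl]but-1-en-1-yl]-7-methyl-1,7,8,8a-tetrahydro-6H-isochromen-6-one (CNP0432723.2) | C[C@H]1CCO[C@@H]1[C@](C)(O)/C=C/C1=CC2=C(Cl)C(=O)[C@](C)(O)[C@H](O)[C@@H]2CO1 | target

**Step count and risks**

Total step count: 26. Longest linear sequence: 17 steps (steps 1–15, 25, 26, from 1); the side chain takes 9 steps (16–24) from 19.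

Steps most likely to fail:

1. Step 12 (key step). Hydroxymercuration next to the quaternary C4 may be slow, the trifluoroacetic acid released may strip the triethylsilyl ether, or the aldol product may dehydrate to the enone. Fallback, setting out from 13: the enol ether is hydrolysed with dilute aqueous acetic acid in THF to the mercury-free 6-deoxy-5-keto aldehyde F1. This is cyclised with a catalytic amine base (DBU, toluene, 0 °C) in an ordinary intramolecular aldol, in which only the methyl ketone can enolise towards C5. The fallback comes back to the route at 15.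

2. Step 15. Sulfonylation may occur at the wrong enol oxygen (on C6) or give a mixture of regioisomeric triflates. Fallback, setting out from 17: the tertiary triethylsilyl ether is removed selectively (PPTS, MeOH) to give the 7-hydroxy chloro-dione F2. Its C7 hydroxyl and the only enol oxygen it can reach (on C6) are tied together with tBu2Si(OTf)2/Et3N as the five-membered enol silylene F3, which leaves C4a as the sole ketone. The dilithio derivative of 32 (2 equiv n-BuLi, THF, −78 °C) adds to that ketone to give the tertiary propargylic alcohol F4. HF·pyridine then removes both silylenes, and the resulting β-hydroxy ketone loses water (Stork–Danheiser-type transposition, completed by the DBU of step 26). The fallback comes back to the route at 34 and goes on to 35.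

3. Step 26. The closure may go 5-exo, the base may trigger dehydration across C8–C8a, or the polar triol enynone may decompose during fluoride treatment. Fallback, setting out from 33: diethylamine is added to the alkynyl enone (THF, rt) to give the C3 diethylamino dienone F5, which fixes the site of attack at C3. HF·pyridine gives the desilylated amino dienone F6. Mild acid (AcOH, CH2Cl2) then lets the C1 hydroxyl replace the amine by addition–elimination, as in chromone synthesis from enaminones. The fallback comes back to the route at 35.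

**Further compounds**

F1 | step 12 | 6-deoxy-5-keto aldehyde (open-chain, O1/O8 silylene, C7–OSiEt3) | O=C[C@H]1CO[Si](C(C)(C)C)(C(C)(C)C)O[C@H]1[C@@](C)(O[Si](CC)(CC)CC)C(C)=O
F2 | step 15 | 7-hydroxy 5-chloro ring A 1,3-dione (O1/O8 silylene) | O=C1C(Cl)=C(O)[C@H]2CO[Si](C(C)(C)C)(C(C)(C)C)O[C@H]2[C@@]1(C)O
F3 | step 15 | O6,O7-(di-tert-butylsilanediyl) enol silylene with C4a ketone | O=C1C(Cl)=C3O[Si](C(C)(C)C)(C(C)(C)C)O[C@]3(C)[C@@H]4O[Si](C(C)(C)C)(C(C)(C)C)OC[C@H]14
F4 | step 15 | C4a tertiary propargylic alcohol from addition of metallated 32 to F3 (C4a epimers) | OC1(C#C/C=C/[C@@](C)(O)[C@H]5OCC[C@@H]5C)C(Cl)=C3O[Si](C(C)(C)C)(C(C)(C)C)O[C@]3(C)[C@@H]4O[Si](C(C)(C)C)(C(C)(C)C)OC[C@H]14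
F5 | step 26 | C3 diethylamino dienone from 33 (C3=C4 geometry open) | O=C1C(Cl)=C(C=C(N(CC)CC)/C=C/[C@@](C)(O)[C@H]3OCC[C@@H]3C)[C@H]2CO[Si](C(C)(C)C)(C(C)(C)C)O[C@H]2[C@@]1(C)O[Si](CC)(CC)CC
F6 | step 26 | desilylated C3 diethylamino dienone | O=C1C(Cl)=C(C=C(N(CC)CC)/C=C/[C@@](C)(O)[C@H]3OCC[C@@H]3C)[C@@H](CO)[C@@H](O)[C@@]1(C)O
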